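Numbering: oxepane ring O1, C2 (quaternary, CH3), C3 (CHOH), C4, C5, C6 (=C8H-C9H2OH), C7 (OCH2); side chain C1'-C3' (CH2), C4' (CHCH3), C5' (C=O), C6'H=C7'(CH3)-CH(CH3)2.
Enabling feature: in the seven-membered ring O1 lies between the fully substituted C2 and C7. Removing O1 and bonding C2 to C7 leaves a six-membered 2,2-disubstituted 3-oxycyclohexanone (C7 as C=O), the reduction product of a prochiral cyclohexane-1,3-dione.
Cuts, in retrosynthetic order: C5'-C6' (alkenyllithium plus aldehyde), C7H2 back to a lactone C=O, C6=C8 (lactone aldol and elimination), C2-O1 and O1-C7 (oxygen insertion), C2'-C3' (cross-metathesis), C2-C1' (allylation).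
Forward: the six-membered carbocycle is allylated and desymmetrised, and the chain is joined as far as C5'. Oxygen insertion then enlarges the carbocycle to the oxepane ring, followed by the C6 alkylidene, the deoxygenation of C7 and, last, the enone.
Stereochemistry: C2 and C3 come from one ketoreductase reduction (C2 later migrates with retention), C4' from (S)-Roche ester, the 6E alkene from an E1cB elimination, and the 6'E alkene from a syn carboalumination.

Key step: step 9

Assumption: an anti-Prelog ketoreductase that reduces the allylated dione to the (2S,3R)-ketol is picked by a routine screen of a commercial enzyme panel, which is usual practice for 2,2-disubstituted cyclohexane-1,3-diones.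
Abbreviations in names: TBSO = (tert-butyldimethylsilyl)oxy; TBDPSO = (tert-butyldiphenylsilyl)oxy.

Step 1
Reactants: 1 2-methylcyclohexane-1,3-dione; 2 allyl acetate
Product: 3 2-allyl-2-methylcyclohexane-1,3-dione (achiral, prochiral at C2)
Conditions: Pd(PPh3)4 (2 mol %), DBU (1.05 equiv), THF, rt to 50 °C
Reagents that add atoms: none
Why: Tsuji-Trost allylation, in which zerovalent palladium ionises allyl acetate and the soft dione enolate is allylated at carbon to form C2-C1', while any O-allyl enol ether is re-ionised by the same catalyst and funnelled to the C-allyl dione.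

Step 2
Reactants: 3 2-allyl-2-methylcyclohexane-1,3-dione
Product: 4 (2S,3R)-2-allyl-3-hydroxy-2-methylcyclohexan-1-one (hydroxyl cis to methyl)
Conditions: ketoreductase (panel-selected, anti-Prelog), NADP+ (cat.), i-PrOH (10 vol %), KH2PO4/K2HPO4 buffer pH 7.0, 30 °C
Reagents that add atoms: none
Why: Ketoreductase desymmetrisation of a 2,2-disubstituted cyclohexane-1,3-dione, in which the active site binds one of the two enantiotopic carbonyl groups and delivers hydride to one face only, so a single reduction sets C3 (R) and, by breaking the symmetry, the quaternary C2 (S).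

Step 3
Reactants: 4 (2S,3R)-ketol
Product: 5 (2S,3R)-2-allyl-3-(TBSO)-2-methylcyclohexan-1-one
Conditions: TBSOTf (1.2 equiv), 2,6-lutidine (2 equiv), CH2Cl2, -78 to 0 °C
Reagents that add atoms: tert-butyldimethylsilyl triflate CC(C)(C)[Si](C)(C)OS(=O)(=O)C(F)(F)F
Why: Silyl ether formation with a silyl triflate, which is reactive enough for the neopentyl-type C3 hydroxyl in the cold, while the weak hindered base neither enolises the ketone nor triggers retro-aldol cleavage.

Step 4
Reactants: 6 methyl (S)-3-hydroxy-2-methylpropanoate (Roche ester)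
Product: 7 methyl (S)-3-(TBSO)-2-methylpropanoate
Conditions: TBSCl (1.1 equiv), imidazole (2 equiv), CH2Cl2, 0 °C to rt
Reagents that add atoms: tert-butyldimethylsilyl chloride CC(C)(C)[Si](C)(C)Cl
Why: Imidazole-promoted silylation of a primary alcohol, which does not touch the stereocentre that becomes C4'.

Step 5
Reactants: 7 silylated Roche ester
Product: 8 (S)-3-(TBSO)-2-methylpropanal
Conditions: i-Bu2AlH (1.05 equiv), CH2Cl2, -78 °C; aq. potassium sodium tartrate
Reagents that add atoms: none
Why: Partial reduction of an ester to the aldehyde with i-Bu2AlH at low temperature, a routine operation on this ester, with a cold neutral work-up and immediate use protecting the alpha stereocentre.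

Step 6
Reactants: 8 (S)-aldehyde
Product: 9 (R)-tert-butyldimethyl[(2-methylbut-3-en-1-yl)oxy]silane
Conditions: Ph3PCH3Br (1.3 equiv), n-BuLi (1.25 equiv), THF, 0 °C; then 8, -78 °C to rt
Reagents that add atoms: methyltriphenylphosphonium bromide C[P+](c1ccccc1)(c1ccccc1)c1ccccc1.[Br-]
Why: Wittig methylenation, in which the non-stabilised ylide adds to the aldehyde faster than it deprotonates it, so the future C4' centre is retained (S becomes R only through a change of CIP priorities).

Step 7
Reactants: 5 allyl ketone; 9 butenyl silyl ether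
Product: 10 (2S,3R)-3-(TBSO)-2-[(2E,4R)-5-(TBSO)-4-methylpent-2-en-1-yl]-2-methylcyclohexan-1-one
Conditions: 9 (3 equiv), second-generation Hoveyda-Grubbs catalyst RuCl2(SIMes)(=CH-C6H4-2-O-i-Pr) (5 mol %), 1,4-benzoquinone (10 mol %), CH2Cl2, 40 °C
Reagents that add atoms: none
Why: Olefin cross-metathesis of two terminal alkenes that both homodimerise slowly, driven by loss of ethene and by an excess of the cheaper partner, with benzoquinone holding back ruthenium hydride-induced double-bond migration toward C4' and the alkene geometry being irrelevant because it is saturated next.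

Step 8
Reactants: 10 cross-metathesis product
Product: 11 (2S,3R)-3-(TBSO)-2-[(4R)-5-(TBSO)-4-methylpentyl]-2-methylcyclohexan-1-one
Conditions: H2 (1 atm), PtO2 (5 mol %), EtOAc, rt
Reagents that add atoms: none
Why: Heterogeneous catalytic hydrogenation, with platinum preferred to palladium because it isomerises alkenes far less and so leaves the allylic C4' centre intact, while the hindered ketone and the silyl ethers are inert under these neutral conditions.

Step 9
Reactants: 11 (2S,3R)-cyclohexanone
Product: 13 (6R,7S)-6-(TBSO)-7-[(4R)-5-(TBSO)-4-methylpentyl]-7-methyloxepan-2-one (lactone C2 = C7 and lactone C7 = C2 of the target numbering), via Criegee adduct 12 (not isolated)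
Conditions: mCPBA (3 equiv), CH2Cl2, 0 °C to rt
Reagents that add atoms: 3-chloroperbenzoic acid OOC(=O)c1cccc(Cl)c1
Why: Baeyer-Villiger oxidation: the peracid adds to the C7 carbonyl (helped by the carboxylic acid that is liberated) to give Criegee adduct 12, and C2, aligned antiperiplanar to the O-O bond, shifts from C7 to the proximal peroxide oxygen as 3-chlorobenzoate leaves, which makes C2-O1 and O1-C7 in one event. The closest known reaction type is the peracid ring expansion of alpha-quaternary cyclohexanones to epsilon-caprolactones. The seven-membered ring arises by insertion of O1 into the six-membered carbocycle (a 1,2-shift with ring enlargement) and not by an end-to-end cyclisation, so no substitution at a tertiary carbon and no medium-ring closure is required. The oxygen-bearing stereocentre C2 is controlled by the migrating carbon itself, which keeps its configuration in the suprafacial shift, so the S centre of step 2 becomes the S tertiary ether carbon while C3 and C4' are untouched. The step needs C2 and not the C6 methylene to migrate, and the full substitution of C2, which best carries the developing positive charge, secures this even next to the inductively withdrawing C3 silyloxy group. Chemoselectivity is secured because step 8 has removed the only alkene and because the C3 silyl ether blocks retro-aldol cleavage and acyl transfer to a six-membered lactone.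

Step 10
Reactants: 14 (Z)-but-2-ene-1,4-diol
Product: 15 (Z)-1,4-bis(TBDPSO)but-2-ene
Conditions: TBDPSCl (2.1 equiv), imidazole (4 equiv), DMF, rt
Reagents that add atoms: tert-butyldiphenylsilyl chloride CC(C)(C)[Si](Cl)(c1ccccc1)c1ccccc1
Why: Imidazole-promoted silylation of both primary hydroxyls of a symmetrical diol, so no selectivity is needed.

Step 11
Reactants: 15 bis-silyl ether
Product: 17 2-(TBDPSO)acetaldehyde, via secondary ozonide 16 (not isolated)
Conditions: O3, CH2Cl2, -78 °C; then Me2S, -78 °C to rt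
Reagents that add atoms: ozone [O-][O+]=O
Why: Ozonolysis with reductive work-up, in which the symmetrical alkene gives two molecules of the same aldehyde.

Step 12
Reactants: 13 lactone; 17 2-(TBDPSO)acetaldehyde
Product: 19 (6R,7S)-3-[2-(TBDPSO)-1-hydroxyethyl]-6-(TBSO)-7-[(4R)-5-(TBSO)-4-methylpentyl]-7-methyloxepan-2-one (diastereomers at C6 and C8 of the target numbering), via lithium enolate 18 (not isolated)
Conditions: LiN(i-Pr)2 (1.15 equiv), THF, -78 °C; then 17 (1.3 equiv), -78 °C; sat. aq. NH4Cl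
Reagents that add atoms: none
Why: Aldol addition of a lactone lithium enolate, which forms C6-C8 at the only enolisable position of 13, with the two new centres needing no control because step 13 erases both.

Step 13
Reactants: 19 aldol adduct
Product: 21 (3E,6R,7S)-3-[2-(TBDPSO)ethylidene]-6-(TBSO)-7-[(4R)-5-(TBSO)-4-methylpentyl]-7-methyloxepan-2-one, via mesylate 20 (not isolated)
Conditions: MsCl (1.5 equiv), Et3N (3 equiv), CH2Cl2, 0 °C; then DBU (3 equiv), 0 °C to rt
Reagents that add atoms: none
Why: Mesylation and E1cB elimination, in which DBU removes the acidic C6 proton of either diastereomer and the enolate expels mesylate through the arrangement that keeps C9 away from the C7 carbonyl, giving the more stable, tiglate-like E-alkylidene lactone with C9 anti to C7.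

Step 14
Reactants: 21 E-alkylidene lactone
Product: 23 (3E,6R,7S)-3-[2-(TBDPSO)ethylidene]-6-(TBSO)-7-[(4R)-5-(TBSO)-4-methylpentyl]-7-methyloxepan-2-yl acetate (both epimers at the acetal carbon C7 of the target numbering), via aluminium hemiacetal 22 (not isolated)
Conditions: i-Bu2AlH (1.5 equiv), CH2Cl2, -78 °C; then pyridine (3 equiv), DMAP (2 equiv), Ac2O (6 equiv), -78 to -20 °C
Reagents that add atoms: acetic anhydride CC(=O)OC(C)=O
Why: Reductive acetylation of an ester, in which i-Bu2AlH adds once in the 1,2 sense to the lactone carbonyl, hemiacetal 22 persists at -78 °C, and acylation in the same flask fixes it as the cyclic alpha-acetoxy ether before it can open to the hydroxy enal.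

Step 15
Reactants: 23 alpha-acetoxy ether
Product: 25 (2S,3R,6E)-3-(TBSO)-6-[2-(TBDPSO)ethylidene]-2-[(4R)-5-(TBSO)-4-methylpentyl]-2-methyloxepane, via oxocarbenium ion 24 (not isolated)
Conditions: Et3SiH (5 equiv), BF3·OEt2 (1.5 equiv), CH2Cl2, -78 °C; sat. aq. NaHCO3
Reagents that add atoms: none
Why: Ionic hydrogenation of an alpha-acetoxy ether, in which BF3 ionises the acetate to the conjugated ion 24 and the silane delivers hydride to C7, the carbon next to oxygen that carries most of the charge (as in Ferrier-type reductions), so the 6E alkene stays in place and the low temperature spares the silyl ethers and the tertiary C2-O1 bond.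

Step 16
Reactants: 25 tris-silyl ether
Product: 26 (2R)-5-{(2S,3R,6E)-3-(TBSO)-6-[2-(TBDPSO)ethylidene]-2-methyloxepan-2-yl}-2-methylpentan-1-ol
Conditions: camphorsulfonic acid (0.1 equiv), MeOH/CH2Cl2 1:1, 0 °C
Reagents that add atoms: none
Why: Acid-catalysed methanolysis of silyl ethers follows steric access, so the unhindered primary TBS ether at C5' is cleaved while the neopentyl-type secondary TBS ether at C3 and the acid-stable TBDPS ether at C9 remain.

Step 17
Reactants: 26 primary alcohol
Product: 27 (2R)-5-{(2S,3R,6E)-3-(TBSO)-6-[2-(TBDPSO)ethylidene]-2-methyloxepan-2-yl}-2-methylpentanal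
Conditions: TEMPO (0.1 equiv), PhI(OAc)2 (1.1 equiv), CH2Cl2, rt
Reagents that add atoms: none
Why: Oxoammonium (TEMPO) oxidation stops at the aldehyde and is non-basic, so C4' does not epimerise and the alkene and silyl ethers are left alone.

Step 18
Reactants: 28 3-methylbut-1-yne
Product: 30 (E)-1-iodo-2,3-dimethylbut-1-ene, via alkenylalane 29 (not isolated)
Conditions: Me3Al (2 equiv), Cp2ZrCl2 (0.2 equiv), CH2Cl2, 0 °C to rt; then I2, THF, -30 to 0 °C
Reagents that add atoms: trimethylaluminium C[Al](C)C; iodine [I][I]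
Why: Negishi zirconium-catalysed carboalumination adds methyl and aluminium syn across the alkyne with aluminium at the terminal carbon, and iodinolysis proceeds with retention, which fixes methyl cis to iodine (E).

Step 19
Reactants: 30 (E)-alkenyl iodide; 27 aldehyde
Product: 32 (3E,6R)-9-{(2S,3R,6E)-3-(TBSO)-6-[2-(TBDPSO)ethylidene]-2-methyloxepan-2-yl}-2,3,6-trimethylnon-3-en-5-ol (both epimers at the carbinol C5'), via alkenyllithium 31 (not isolated)
Conditions: 30 (1.5 equiv), t-BuLi (3.0 equiv), Et2O, -78 °C; then 27, -78 °C; sat. aq. NH4Cl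
Reagents that add atoms: none
Why: Lithium-iodine exchange with retention of alkene geometry followed by 1,2-addition to the aldehyde forms C5'-C6', addition outruns enolisation at -78 °C, and the new carbinol centre needs no control since it is oxidised next.

Step 20
Reactants: 32 allylic alcohol
Product: 33 (3E,6R)-9-{(2S,3R,6E)-3-(TBSO)-6-[2-(TBDPSO)ethylidene]-2-methyloxepan-2-yl}-2,3,6-trimethylnon-3-en-5-one
Conditions: Dess-Martin periodinane (1.5 equiv), CH2Cl2, 0 °C to rt
Reagents that add atoms: none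
Why: Dess-Martin oxidation of a secondary allylic alcohol under nearly neutral conditions converges both carbinol epimers on one enone without moving the alkene or epimerising C4'.

Step 21
Reactants: 33 bis-silyl enone
Product: 34 montanol, (3E,6R)-9-[(2S,3R,6E)-3-hydroxy-6-(2-hydroxyethylidene)-2-methyloxepan-2-yl]-2,3,6-trimethylnon-3-en-5-one
Conditions: HF·pyridine, pyridine, THF, 0 °C to rt
Reagents that add atoms: none
Why: Fluoride-driven global desilylation, in which pyridine-buffered HF cleaves both the hindered C3 TBS ether and the C9 TBDPS ether through Si-F bond formation and, being non-basic, preserves the C4' centre alpha to the ketone and both alkene geometries.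

Compound list
1 | 2-methylcyclohexane-1,3-dione | CC1C(=O)CCCC1=O | starting material
2 | allyl acetate | C=CCOC(C)=O | starting material
3 | 2-allyl-2-methylcyclohexane-1,3-dione | C=CCC1(C)C(=O)CCCC1=O | intermediate
4 | (2S,3R)-2-allyl-3-hydroxy-2-methylcyclohexan-1-one | C=CC[C@]1(C)C(=O)CCC[C@H]1O | intermediate
5 | (2S,3R)-2-allyl-3-(TBSO)-2-methylcyclohexan-1-one | C=CC[C@]1(C)C(=O)CCC[C@H]1O[Si](C)(C)C(C)(C)C | intermediate
6 | methyl (S)-3-hydroxy-2-methylpropanoate | OC[C@H](C)C(=O)OC | starting material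
7 | methyl (S)-3-(TBSO)-2-methylpropanoate | CC(C)(C)[Si](C)(C)OC[C@H](C)C(=O)OC | intermediate
8 | (S)-3-(TBSO)-2-methylpropanal | CC(C)(C)[Si](C)(C)OC[C@H](C)C=O | intermediate
9 | (R)-tert-butyldimethyl[(2-methylbut-3-en-1-yl)oxy]silane | CC(C)(C)[Si](C)(C)OC[C@H](C)C=C | intermediate
10 | (2S,3R)-3-(TBSO)-2-[(2E,4R)-5-(TBSO)-4-methylpent-2-en-1-yl]-2-methylcyclohexan-1-one | CC(C)(C)[Si](C)(C)OC[C@H](C)/C=C/C[C@]1(C)C(=O)CCC[C@H]1O[Si](C)(C)C(C)(C)C | intermediate
11 | (2S,3R)-3-(TBSO)-2-[(4R)-5-(TBSO)-4-methylpentyl]-2-methylcyclohexan-1-one | CC(C)(C)[Si](C)(C)OC[C@H](C)CCC[C@]1(C)C(=O)CCC[C@H]1O[Si](C)(C)C(C)(C)C | intermediate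
12 | Criegee adduct of 11: C7 bears OH and 3-chlorobenzoylperoxy | CC(C)(C)[Si](C)(C)OC[C@H](C)CCC[C@]1(C)C(O)(OOC(=O)c2cccc(Cl)c2)CCC[C@H]1O[Si](C)(C)C(C)(C)C | intermediate
13 | (6R,7S)-6-(TBSO)-7-[(4R)-5-(TBSO)-4-methylpentyl]-7-methyloxepan-2-one | CC(C)(C)[Si](C)(C)OC[C@H](C)CCC[C@]1(C)OC(=O)CCC[C@H]1O[Si](C)(C)C(C)(C)C | intermediate
14 | (Z)-but-2-ene-1,4-diol | OC/C=C\CO | starting material
15 | (Z)-1,4-bis(TBDPSO)but-2-ene | CC(C)(C)[Si](c1ccccc1)(c1ccccc1)OC/C=C\CO[Si](c1ccccc1)(c1ccccc1)C(C)(C)C | intermediate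
16 | 3,5-bis[(TBDPSO)methyl]-1,2,4-trioxolane | CC(C)(C)[Si](c1ccccc1)(c1ccccc1)OCC1OOC(CO[Si](c2ccccc2)(c2ccccc2)C(C)(C)C)O1 | intermediate
17 | 2-(TBDPSO)acetaldehyde | CC(C)(C)[Si](c1ccccc1)(c1ccccc1)OCC=O | intermediate
18 | lithium enolate of 13 (C7-OLi, C6=C7) | CC(C)(C)[Si](C)(C)OC[C@H](C)CCC[C@]1(C)OC(O[Li])=CCC[C@H]1O[Si](C)(C)C(C)(C)C | intermediate
19 | (6R,7S)-3-[2-(TBDPSO)-1-hydroxyethyl]-6-(TBSO)-7-[(4R)-5-(TBSO)-4-methylpentyl]-7-methyloxepan-2-one | CC(C)(C)[Si](C)(C)OC[C@H](C)CCC[C@]1(C)OC(=O)C(C(O)CO[Si](c2ccccc2)(c2ccccc2)C(C)(C)C)CC[C@H]1O[Si](C)(C)C(C)(C)C | intermediate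
20 | C8 methanesulfonate of 19 | CC(C)(C)[Si](C)(C)OC[C@H](C)CCC[C@]1(C)OC(=O)C(C(CO[Si](c2ccccc2)(c2ccccc2)C(C)(C)C)OS(C)(=O)=O)CC[C@H]1O[Si](C)(C)C(C)(C)C | intermediate
21 | (3E,6R,7S)-3-[2-(TBDPSO)ethylidene]-6-(TBSO)-7-[(4R)-5-(TBSO)-4-methylpentyl]-7-methyloxepan-2-one | CC(C)(C)[Si](C)(C)OC[C@H](C)CCC[C@]1(C)OC(=O)/C(=C/CO[Si](c2ccccc2)(c2ccccc2)C(C)(C)C)CC[C@H]1O[Si](C)(C)C(C)(C)C | intermediate
22 | diisobutylaluminium hemiacetal of 21 (C7-H, C7-OAl-i-Bu2) | CC(C)(C)[Si](C)(C)OC[C@H](C)CCC[C@]1(C)OC(O[Al](CC(C)C)CC(C)C)/C(=C/CO[Si](c2ccccc2)(c2ccccc2)C(C)(C)C)CC[C@H]1O[Si](C)(C)C(C)(C)C | intermediate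
23 | (3E,6R,7S)-3-[2-(TBDPSO)ethylidene]-6-(TBSO)-7-[(4R)-5-(TBSO)-4-methylpentyl]-7-methyloxepan-2-yl acetate | CC(C)(C)[Si](C)(C)OC[C@H](C)CCC[C@]1(C)OC(OC(C)=O)/C(=C/CO[Si](c2ccccc2)(c2ccccc2)C(C)(C)C)CC[C@H]1O[Si](C)(C)C(C)(C)C | intermediate
24 | cyclic oxocarbenium ion O1=C7 conjugated with C6=C8 | CC(C)(C)[Si](C)(C)OC[C@H](C)CCC[C@]1(C)[O+]=C/C(=C/CO[Si](c2ccccc2)(c2ccccc2)C(C)(C)C)CC[C@H]1O[Si](C)(C)C(C)(C)C | intermediate
25 | (2S,3R,6E)-3-(TBSO)-6-[2-(TBDPSO)ethylidene]-2-[(4R)-5-(TBSO)-4-methylpentyl]-2-methyloxepane | CC(C)(C)[Si](C)(C)OC[C@H](C)CCC[C@]1(C)OC/C(=C/CO[Si](c2ccccc2)(c2ccccc2)C(C)(C)C)CC[C@H]1O[Si](C)(C)C(C)(C)C | intermediate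
26 | (2R)-5-{(2S,3R,6E)-3-(TBSO)-6-[2-(TBDPSO)ethylidene]-2-methyloxepan-2-yl}-2-methylpentan-1-ol | OC[C@H](C)CCC[C@]1(C)OC/C(=C/CO[Si](c2ccccc2)(c2ccccc2)C(C)(C)C)CC[C@H]1O[Si](C)(C)C(C)(C)C | intermediate
27 | (2R)-5-{(2S,3R,6E)-3-(TBSO)-6-[2-(TBDPSO)ethylidene]-2-methyloxepan-2-yl}-2-methylpentanal | O=C[C@H](C)CCC[C@]1(C)OC/C(=C/CO[Si](c2ccccc2)(c2ccccc2)C(C)(C)C)CC[C@H]1O[Si](C)(C)C(C)(C)C | intermediate
28 | 3-methylbut-1-yne | C#CC(C)C | starting material
29 | (E)-(2,3-dimethylbut-1-en-1-yl)dimethylalane | C/C(=C\[Al](C)C)C(C)C | intermediate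
30 | (E)-1-iodo-2,3-dimethylbut-1-ene | C/C(=C\I)C(C)C | intermediate
31 | (E)-(2,3-dimethylbut-1-en-1-yl)lithium | C/C(=C\[Li])C(C)C | intermediate
32 | (3E,6R)-9-{(2S,3R,6E)-3-(TBSO)-6-[2-(TBDPSO)ethylidene]-2-methyloxepan-2-yl}-2,3,6-trimethylnon-3-en-5-ol | C/C(=C\C(O)[C@H](C)CCC[C@]1(C)OC/C(=C/CO[Si](c2ccccc2)(c2ccccc2)C(C)(C)C)CC[C@H]1O[Si](C)(C)C(C)(C)C)C(C)C | intermediate
33 | (3E,6R)-9-{(2S,3R,6E)-3-(TBSO)-6-[2-(TBDPSO)ethylidene]-2-methyloxepan-2-yl}-2,3,6-trimethylnon-3-en-5-one | C/C(=C\C(=O)[C@H](C)CCC[C@]1(C)OC/C(=C/CO[Si](c2ccccc2)(c2ccccc2)C(C)(C)C)CC[C@H]1O[Si](C)(C)C(C)(C)C)C(C)C | intermediate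
34 | montanol | C/C(=C\C(=O)[C@H](C)CCC[C@]1(C)OC/C(=C/CO)CC[C@H]1O)C(C)C | target

Total step count: 21.
Longest linear sequence: 15 steps (1, 3, 4, 5, 10, 11, 13, 19, 21, 23, 25, 26, 27, 32, 33, 34). The branch from 6 through steps 4 to 6 is equally long.

Steps most likely to fail

Step 14, on which step 15 depends.
- **Risk:** The aluminium hemiacetal of this crowded, conjugated seven-membered lactone may open to the hydroxy enal faster than its oxygen is acylated. Over-reduction and loss of the ring would follow.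
- **Fallback:** It sets out from 21 and returns at 25, bypassing 23 and step 15.
  - Excess i-Bu2AlH (CH2Cl2, -78 to 0 °C) would reduce the lactone on purpose to (2E,5R,6S,10R)-5,11-bis(TBSO)-2-[2-(TBDPSO)ethylidene]-6,10-dimethylundecane-1,6-diol F1.
  - A Corey-Kim chlorination (N-chlorosuccinimide, Me2S, CH2Cl2, -20 °C) would convert only the primary allylic C7 hydroxyl, giving the allylic chloride F2. The tertiary C2 hydroxyl is inert to it.
  - NaH in THF (cat. n-Bu4NI, no polar cosolvent, so that the C3 silyl group is not encouraged to migrate) would re-close O1-C7 by a 7-exo-tet Williamson etherification to give 25.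
  - The difficult C2-O1 bond made in step 9 is kept throughout.

Step 2.
- **Risk:** The enzyme may discriminate poorly between the two enantiotopic carbonyl groups, deliver hydride to the wrong face, or turn over slowly.

Step 7.
- **Risk:** Homodimerisation may compete, the catalyst may stall on two encumbered alkenes, and ruthenium hydride-induced double-bond migration could erode C4'.
- **Fallback:** It sets out from 5 and 7 and returns at 11, replacing metathesis by carbonyl olefination.
  - Lemieux-Johnson cleavage of 5 (OsO4 cat., NaIO4, 2,6-lutidine, dioxane/H2O) would give 2-[(1S,2R)-2-(TBSO)-1-methyl-6-oxocyclohexyl]acetaldehyde F3.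
  - Ester 7 would be reduced with excess i-Bu2AlH to (R)-3-(TBSO)-2-methylpropan-1-ol F4.
  - F4 would be converted with I2, PPh3 and imidazole into (S)-tert-butyl(3-iodo-2-methylpropoxy)dimethylsilane F5.
  - F5 would be heated with PPh3 in MeCN to give the phosphonium iodide F6.
  - NaN(SiMe3)2 (THF, -78 °C) would generate the ylide F7, which would react with the aldehyde group of F3 in a Wittig olefination. The hindered ketone stays untouched, and the product is the Z-alkene F8.
  - Hydrogenation under the conditions of step 8 would then give 11.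

Further compounds
F1 | step 14 | (2E,5R,6S,10R)-5,11-bis(TBSO)-2-[2-(TBDPSO)ethylidene]-6,10-dimethylundecane-1,6-diol | CC(C)(C)[Si](C)(C)OC[C@H](C)CCC[C@](C)(O)[C@H](O[Si](C)(C)C(C)(C)C)CC/C(CO)=C\CO[Si](c1ccccc1)(c1ccccc1)C(C)(C)C
F2 | step 14 | allylic chloride, F1 with Cl in place of the primary C7 hydroxyl (tertiary C2 hydroxyl free, E alkene) | CC(C)(C)[Si](C)(C)OC[C@H](C)CCC[C@](C)(O)[C@H](O[Si](C)(C)C(C)(C)C)CC/C(CCl)=C\CO[Si](c1ccccc1)(c1ccccc1)C(C)(C)C
F3 | step 7 | 2-[(1S,2R)-2-(TBSO)-1-methyl-6-oxocyclohexyl]acetaldehyde | O=CC[C@]1(C)C(=O)CCC[C@H]1O[Si](C)(C)C(C)(C)C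
F4 | step 7 | (R)-3-(TBSO)-2-methylpropan-1-ol | CC(C)(C)[Si](C)(C)OC[C@H](C)CO
F5 | step 7 | (S)-tert-butyl(3-iodo-2-methylpropoxy)dimethylsilane | CC(C)(C)[Si](C)(C)OC[C@H](C)CI
F6 | step 7 | [(S)-3-(TBSO)-2-methylpropyl]triphenylphosphonium iodide | CC(C)(C)[Si](C)(C)OC[C@H](C)C[P+](c1ccccc1)(c1ccccc1)c1ccccc1.[I-]
F7 | step 7 | [(S)-3-(TBSO)-2-methylpropylidene]triphenylphosphorane | CC(C)(C)[Si](C)(C)OC[C@H](C)C=P(c1ccccc1)(c1ccccc1)c1ccccc1
F8 | step 7 | (2S,3R)-3-(TBSO)-2-[(2Z,4R)-5-(TBSO)-4-methylpent-2-en-1-yl]-2-methylcyclohexan-1-one | CC(C)(C)[Si](C)(C)OC[C@H](C)/C=C\C[C@]1(C)C(=O)CCC[C@H]1O[Si](C)(C)C(C)(C)C
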